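Readings and results come from a simulation with constants of no real substance; noise was put on by code.

At early times green and red can't be told apart: at 2.00 min they stand at 3.3% and 3.2% of product, and at 8.00 min at 14.0% and 14.1%, although c(capture agent) differs between them by 0.400 mM.

| setting | green | red | theta | zeta | beta |
|---|---|---|---|---|---|
| starting material | 23 mM | 23 mM | 23 mM | 23 mM | 23 mM |
| partner | 57.5 mM | 57.5 mM | 57.5 mM | 57.5 mM | 57.5 mM |
| capture agent | 0.040 mM | 0.44 mM | 0.0500 mM | 0.150 mM | 0.500 mM |
| free catalyst | 0.57 mM | 0.57 mM | 0.57 mM | 0.57 mM | 0.57 mM |
| remark | run made earlier | run made earlier |  |  |  |
| time |  |  | 10 min | 10 min | 10 min |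

- green (time / min: product / %, starting material / %): 0.500: 0.4, 97.9; 0.833: 0.6, 97.8; 1.33: 1.8, 96.1; 2.00: 3.3, 95.5; 3.00: 5.1, 93.2; 5.00: 8.6, 90.1; 8.00: 14.0, 84.5
- red (time / min: product / %, starting material / %): 0.500: 0.6, 98.3; 0.833: 1.2, 97.4; 1.33: 1.5, 96.4; 2.00: 3.2, 95.2; 3.00: 5.4, 93.0; 5.00: 8.5, 89.7; 8.00: 14.1, 84.8

(each reading ± 0.3 percentage points)

- a reading or a percentage of product counts all its forms, free or not
- "hardly changes" means that all values lie within two and a half points (for a concentration: within two and a half percent of the largest)

- amount of product at the end, in percent of the starting material charged for theta, zeta, beta, in this order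
- the course of these numbers from the first flask to the last (hardly changes / rises all the way / falls, then rises / falls all the way / rises, then falls)

One chemist holds that the capture agent is a slow poison which takes catalyst one for one, late enough that runs ending at 8.00 min hardly show it, and she points out that beta charges it at 87.7% of the free catalyst, against 77.2% in red. On her view beta could keep 12.3% of its catalyst over the last stretch, and, starting from red's 14.1% and red's mean slope, it would creep to about 14.5% at 10 min.

The other chemist, whose side I take, calls the agent a bystander and treats it as a small correction to a large product line, asking what size of correction the readings could hide. The difference of two readings scatters by 0.42 percentage points, and a shift that grew in proportion to time up to 10 min would reach 0.53 points, which I call the capture ceiling: the end-of-run shift in product that a step in c(capture agent) as wide as the one from green to red could hide within one standard deviation of a difference. Scaled in proportion to the step from theta to beta, it becomes 0.6 points, well inside the margin of the answer, so I commit to a course that hardly changes.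

The forecast gives 17.5%, 17.5% and 17.5% for theta, zeta and beta, and says “the course should be flat”.

The flasks give 17.7%, 17.6% and 17.4%, a course that hardly changes, and theta and beta stand 0.3 points apart, less than the ceiling of 0.6 points.

    catalyst intermediate A → catalyst intermediate B (k = 5.50 /min)
    catalyst intermediate C → free catalyst + product (k = 1.20 /min)
    crystals ⇌ product, rate k3*(cs3 - [product]) while solid is left; crystals form when [product] > cs3 (solubility = 19.0 mM, k = 1.00 /min)
    catalyst intermediate A + capture agent → trapped intermediate (k = 44.0 /M/min)
    starting material + catalyst intermediate A → spent catalyst (k = 1.60 /M/min)
    starting material + catalyst intermediate B → catalyst intermediate C (k = 1900 /M/min)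
    partner + free catalyst → catalyst intermediate A (k = 66.0 /M/min)

Trapping is the small term here: by 10.0 min beta holds 3.00% of its catalyst as trapped intermediate, against 58.0% as catalyst intermediate C, the resting state, and taking the trapping step away barely moves beta's product. Scaled to the step from theta to zeta, the ceiling is 0.13 points, and those flasks stand 0.1 points apart. Beta's product is 17.4% at 10 min and 99.7% at 100 min, the hour of the reading being the main reason for that gap, and the poison view has its region at that later hour, where beta holds 14.9% of its catalyst as trapped intermediate, against 1.50% in theta.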